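**Retrosynthetic overview**
1. The target comes from its tetramethyl ether 13 (BBr3) and 13 from the 2-silyl enone 12 (fluoride); the seven-membered carbocycle is the only ring made and is closed in step 7.
2. Key disconnection: the bond between the carbonyl carbon C1 and the α-vinyl carbon C2 of the cyclohept-2-en-1-one, made together with the C3–styryl bond, so that 12 comes from the open-chain silyl-alkynyl ester 10 and (E)-styrylboronic acid by a nickel-catalysed anti-carbometallative acylation.
3. Enabling feature: the ring double bond C2=C3, whose C3 carries the exocyclic styryl arm and the ring CH2 (C4) and whose C2 is bonded to the ring carbonyl C1. This pair is an alkyne in the precursor, capped on C2 with a temporary benzyldimethylsilyl group that steers nickel to C2 and is removed in step 8.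
4. The alkyne comes from the methyl ketone of keto ester 7 (enol triflate, elimination, silylation). The two aryl-bearing centres C5 and C6 come from two successive rhodium/BINAP-catalysed 1,4-additions of arylboronic acids to the linear dienone ester 3.
5. Compound 3, which already holds all seven ring carbons, comes from a Wittig reaction of ethyl (E)-4-oxobut-2-enoate.

Key step: step 7

Assumption: (S)-BINAP–rhodium is taken to transfer the aryl group to the α-si face of an (E)-enone or (E)-enoate, as in the accepted model for this catalyst, which leads to the 4S and 3S centres drawn; if either addition shows the opposite sense, (R)-BINAP is used in that step.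

**Route**

Step 1
Reactants: 1 ethyl (E)-4-oxobut-2-enoate; 2 1-(triphenylphosphoranylidene)propan-2-one
Product: 3 ethyl (2E,4E)-6-oxohepta-2,4-dienoate
Conditions: CH2Cl2, rt
Reagents that add atoms: none
Why: Wittig olefination with the stabilised acetonylidene ylide is selective for the aldehyde and for the E-alkene, and should give the linear dienone ester that already contains all seven carbons of the future ring.

Step 2
Reactants: 3 ethyl (2E,4E)-6-oxohepta-2,4-dienoate; 4 (3,5-dimethoxyphenyl)boronic acid
Product: 5 ethyl (2E,4S)-4-(3,5-dimethoxyphenyl)-6-oxohept-2-enoate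
Conditions: [Rh(OH)((S)-BINAP)]2 (1.5 mol %), 4 (1.5 equiv), dioxane/H2O 10:1, 35 °C
Reagents that add atoms: none
Why: Rhodium-catalysed asymmetric 1,4-addition of an arylboronic acid (Hayashi–Miyaura reaction) should occur at the enone, which is far more reactive than the enoate, so the aryl group enters β to the ketone and the BINAP-bound aryl-rhodium selects the alkene face that gives the 4S centre.

Step 3
Reactants: 5 ethyl (2E,4S)-4-(3,5-dimethoxyphenyl)-6-oxohept-2-enoate; 6 (3,4-dimethoxyphenyl)boronic acid
Product: 7 ethyl (3S,4S)-3-(3,4-dimethoxyphenyl)-4-(3,5-dimethoxyphenyl)-6-oxoheptanoate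
Conditions: Rh(acac)(C2H4)2 (3 mol %), (S)-BINAP (3.3 mol %), 6 (3 equiv), dioxane/H2O 3:1, 100 °C
Reagents that add atoms: none
Why: The same Hayashi–Miyaura addition on the remaining (E)-enoate should be under catalyst control (same ligand, same facial sense) and set the 3S centre next to the existing one, while the water-rich, base-free medium should protonate the rhodium enolate before it can add to the methyl ketone.

Step 4
Reactants: 7 ethyl (3S,4S)-3-(3,4-dimethoxyphenyl)-4-(3,5-dimethoxyphenyl)-6-oxoheptanoate
Product: 8 ethyl (3S,4S)-3-(3,4-dimethoxyphenyl)-4-(3,5-dimethoxyphenyl)-6-[(trifluoromethanesulfonyl)oxy]hept-6-enoate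
Conditions: KN(SiMe3)2 (1.05 equiv), THF, −78 °C; then 2-[N,N-bis(trifluoromethanesulfonyl)amino]-5-chloropyridine, −78 °C
Reagents that add atoms: 2-[N,N-bis(trifluoromethanesulfonyl)amino]-5-chloropyridine, FC(F)(F)S(=O)(=O)N(c1ccc(Cl)cn1)S(=O)(=O)C(F)(F)F
Why: Kinetic deprotonation should go to the methyl group of the ketone (more acidic than the ester, and the other α-CH2 is shielded by the neighbouring tertiary benzylic carbon) and the enolate is O-triflated at low temperature (enol triflate formation), while both stereocentres are β to the carbonyl groups and cannot epimerise.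

Step 5
Reactants: 8 ethyl (3S,4S)-3-(3,4-dimethoxyphenyl)-4-(3,5-dimethoxyphenyl)-6-[(trifluoromethanesulfonyl)oxy]hept-6-enoate
Product: 9 ethyl (3S,4S)-3-(3,4-dimethoxyphenyl)-4-(3,5-dimethoxyphenyl)hept-6-ynoate
Conditions: LiN(iPr)2 (3 equiv), THF, −78 °C; aq. NH4Cl
Reagents that add atoms: none
Why: Base-induced anti elimination of triflate from the 1-alken-2-yl triflate (dehydrotriflation) should give the terminal alkyne, the ester being only reversibly enolised at −78 °C and restored on protonation.

Step 6
Reactants: 9 ethyl (3S,4S)-3-(3,4-dimethoxyphenyl)-4-(3,5-dimethoxyphenyl)hept-6-ynoate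
Product: 10 ethyl (3S,4S)-7-[benzyl(dimethyl)silyl]-3-(3,4-dimethoxyphenyl)-4-(3,5-dimethoxyphenyl)hept-6-ynoate
Conditions: LiN(SiMe3)2 (1.1 equiv), THF, −78 °C; BnMe2SiCl, −78 °C to 0 °C
Reagents that add atoms: benzyl(chloro)dimethylsilane, C[Si](C)(Cl)Cc1ccccc1
Why: The lithium acetylide should form preferentially and be silylated on carbon (alkyne C-silylation), any O-silylated ester enolate reverting to the ester on work-up, which installs the temporary silyl group that directs the key step and can later be cleaved from sp2 carbon by fluoride.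

Step 7
Reactants: 10 ethyl (3S,4S)-7-[benzyl(dimethyl)silyl]-3-(3,4-dimethoxyphenyl)-4-(3,5-dimethoxyphenyl)hept-6-ynoate; 11 [(E)-2-phenylethenyl]boronic acid
Product: 12 (5S,6S)-2-[benzyl(dimethyl)silyl]-6-(3,4-dimethoxyphenyl)-5-(3,5-dimethoxyphenyl)-3-[(E)-2-phenylethenyl]cyclohept-2-en-1-one
Conditions: Ni(OAc)2·4H2O (10 mol %), 2-[2-(diphenylphosphanyl)ethyl]pyridine (10 mol %), 11 (2 equiv), CF3CH2OH, 80 °C
Reagents that add atoms: none
Why: Proposed new method: the styryl group is transferred from boron to divalent nickel and the styrylnickel species adds syn across the alkyne, nickel going to the silicon-bearing carbon (the bulkier, anion-stabilising terminus) and styryl to the carbon that carries the chain. The resulting α-silyl alkenylnickel equilibrates between its E and Z forms and only the isomer with nickel cis to the tether can reach the ester; addition to the ester carbonyl and loss of ethoxide give the enone, and protonolysis of the nickel alkoxide by the solvent returns the catalyst. The closest known reaction type is the nickel-catalysed anti-carbometallative cyclisation of alkyne-tethered electrophiles with arylboronic acids, which with malonate esters gives cyclopent-2-enones by the same alkenylnickel acylation; an alkenylboronic acid, a silyl-capped alkyne and a seven-membered ring are the extensions proposed here. The cycloheptenone ring closes by 7-exo-trig attack of the alkenyl carbon on the ester carbonyl. No stereocentre is created: the two existing centres are not α to the carbonyl and stay as set, and the E geometry of the styryl group comes unchanged from the boronic acid. The step needs regioselective insertion (secured by the silyl group), net anti addition (secured by the isomerisation, eased by the α-silyl and conjugating styryl substituents) and ring closure ahead of protodenickelation (helped by hydrogen-bond activation of the ester by trifluoroethanol and by the trans-diaryl backbone, whose aryl-anti conformer holds the chain ends gauche).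

Step 8
Reactants: 12 (5S,6S)-2-[benzyl(dimethyl)silyl]-6-(3,4-dimethoxyphenyl)-5-(3,5-dimethoxyphenyl)-3-[(E)-2-phenylethenyl]cyclohept-2-en-1-one
Product: 13 (5S,6S)-6-(3,4-dimethoxyphenyl)-5-(3,5-dimethoxyphenyl)-3-[(E)-2-phenylethenyl]cyclohept-2-en-1-one
Conditions: Bu4NF (3 equiv), THF, 0 °C to rt; aq. NH4Cl
Reagents that add atoms: none
Why: Fluoride-induced protodesilylation of an alkenyl benzyldimethylsilane (benzyl lost as toluene, then protonolysis of the C–Si bond) should replace silicon by hydrogen at C2 and leave the dienone and the aryl methyl ethers unchanged.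

Step 9
Reactants: 13 (5S,6S)-6-(3,4-dimethoxyphenyl)-5-(3,5-dimethoxyphenyl)-3-[(E)-2-phenylethenyl]cyclohept-2-en-1-one
Product: 14 (5S,6S)-6-(3,4-dihydroxyphenyl)-5-(3,5-dihydroxyphenyl)-3-[(E)-2-phenylethenyl]cyclohept-2-en-1-one (target, CNP0400050.1)
Conditions: BBr3 (8 equiv), CH2Cl2, −78 °C to rt; then H2O
Reagents that add atoms: none
Why: Lewis-acid cleavage of the four aryl methyl ethers with BBr3 (via aryloxyboranes hydrolysed on work-up) should free the catechol and resorcinol units without touching the stereocentres, neither of which is α to the carbonyl group.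

**Compound list**
1 | ethyl (E)-4-oxobut-2-enoate | CCOC(=O)/C=C/C=O | starting material
2 | 1-(triphenylphosphoranylidene)propan-2-one | CC(=O)C=P(c1ccccc1)(c1ccccc1)c1ccccc1 | starting material
3 | ethyl (2E,4E)-6-oxohepta-2,4-dienoate | CCOC(=O)/C=C/C=C/C(C)=O | intermediate
4 | (3,5-dimethoxyphenyl)boronic acid | COc1cc(OC)cc(c1)B(O)O | starting material
5 | ethyl (2E,4S)-4-(3,5-dimethoxyphenyl)-6-oxohept-2-enoate | CC(=O)C[C@H](c1cc(OC)cc(OC)c1)/C=C/C(=O)OCC | intermediate
6 | (3,4-dimethoxyphenyl)boronic acid | COc1ccc(cc1OC)B(O)O | starting material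
7 | ethyl (3S,4S)-3-(3,4-dimethoxyphenyl)-4-(3,5-dimethoxyphenyl)-6-oxoheptanoate | CC(=O)C[C@H](c1cc(OC)cc(OC)c1)[C@@H](c1ccc(OC)c(OC)c1)CC(=O)OCC | intermediate
8 | ethyl (3S,4S)-3-(3,4-dimethoxyphenyl)-4-(3,5-dimethoxyphenyl)-6-[(trifluoromethanesulfonyl)oxy]hept-6-enoate | C=C(OS(=O)(=O)C(F)(F)F)C[C@H](c1cc(OC)cc(OC)c1)[C@@H](c1ccc(OC)c(OC)c1)CC(=O)OCC | intermediate
9 | ethyl (3S,4S)-3-(3,4-dimethoxyphenyl)-4-(3,5-dimethoxyphenyl)hept-6-ynoate | C#CC[C@H](c1cc(OC)cc(OC)c1)[C@@H](c1ccc(OC)c(OC)c1)CC(=O)OCC | intermediate
10 | ethyl (3S,4S)-7-[benzyl(dimethyl)silyl]-3-(3,4-dimethoxyphenyl)-4-(3,5-dimethoxyphenyl)hept-6-ynoate | C[Si](C)(Cc1ccccc1)C#CC[C@H](c1cc(OC)cc(OC)c1)[C@@H](c1ccc(OC)c(OC)c1)CC(=O)OCC | intermediate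
11 | [(E)-2-phenylethenyl]boronic acid | OB(O)/C=C/c1ccccc1 | starting material
12 | (5S,6S)-2-[benzyl(dimethyl)silyl]-6-(3,4-dimethoxyphenyl)-5-(3,5-dimethoxyphenyl)-3-[(E)-2-phenylethenyl]cyclohept-2-en-1-one | O=C1C([Si](C)(C)Cc2ccccc2)=C(/C=C/c2ccccc2)C[C@H](c2cc(OC)cc(OC)c2)[C@@H](c2ccc(OC)c(OC)c2)C1 | intermediate
13 | (5S,6S)-6-(3,4-dimethoxyphenyl)-5-(3,5-dimethoxyphenyl)-3-[(E)-2-phenylethenyl]cyclohept-2-en-1-one | O=C1C=C(/C=C/c2ccccc2)C[C@H](c2cc(OC)cc(OC)c2)[C@@H](c2ccc(OC)c(OC)c2)C1 | intermediate
14 | (5S,6S)-6-(3,4-dihydroxyphenyl)-5-(3,5-dihydroxyphenyl)-3-[(E)-2-phenylethenyl]cyclohept-2-en-1-one | O=C1C=C(/C=C/c2ccccc2)C[C@H](c2cc(O)cc(O)c2)[C@@H](c2ccc(O)c(O)c2)C1 | target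

Total step count: 9. Longest linear sequence: 9 steps (1 to 14).

**Steps most likely to fail**

1. Step 7 (Proposed new method). Three things may go wrong. The alkenyl–nickel bond may be protonated by the alcohol solvent before E/Z isomerisation and ring closure, giving open-chain hydroalkenylation. Insertion of the hindered silyl alkyne may be slow, with competing protodeboronation of the alkenylboronic acid. The alkenylnickel may fail to add to an unactivated ester in a seven-membered mode. The fallback sets out from 7 and returns at 13, forms the same ring bond by radical chemistry of known type, and makes step 8 unnecessary. Claisen–Schmidt condensation of 7 with benzaldehyde in aqueous ethanolic NaOH, which also saponifies the ester, should give (3S,4S,7E)-3-(3,4-dimethoxyphenyl)-4-(3,5-dimethoxyphenyl)-6-oxo-8-phenyloct-7-enoic acid F1. Horner–Wadsworth–Emmons olefination of its ketone with diethyl {[(4-methylphenyl)sulfonyl]methyl}phosphonate (NaH, 2.2 equiv, THF) should give (3S,4S,7E)-3-(3,4-dimethoxyphenyl)-4-(3,5-dimethoxyphenyl)-6-{[(4-methylphenyl)sulfonyl]methylidene}-8-phenyloct-7-enoic acid F2, either geometry of the new double bond being usable. (PhSe)2 and Bu3P should convert the acid into Se-phenyl (3S,4S,7E)-3-(3,4-dimethoxyphenyl)-4-(3,5-dimethoxyphenyl)-6-{[(4-methylphenyl)sulfonyl]methylidene}-8-phenyloct-7-eneselenoate F3. Bu3SnH (slow addition) and AIBN in benzene at 80 °C then generate the acyl radical, which adds in the 7-endo mode to the sulfonyl-bearing terminus of the diene; the allyl/benzyl-stabilised adduct radical expels the sulfonyl radical and gives 13 directly. Both elementary events, 7-endo cyclisation of acyl radicals from selenoesters and radical addition–fragmentation at vinyl sulfones, are established radical reactions.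

2. Step 3. Aryl transfer to a β-carbon flanked by a tertiary benzylic centre may be slow. Facial control by the catalyst may have to work against the bias of the existing centre. The rhodium ester enolate may be captured by the methyl ketone (conjugate addition–aldol cyclisation to a cyclopentanol) instead of being protonated. The fallback sets out from 1 and returns at 7; it reverses the order of aryl introduction so that the hindered addition is an enone addition and no ketone is present when the ester enolate forms. Acetalisation of 1 (HC(OEt)3, cat. TsOH, EtOH) should give ethyl (E)-4,4-diethoxybut-2-enoate F4. Hayashi–Miyaura addition of 6 (Rh(acac)(C2H4)2, (S)-BINAP, dioxane/H2O, 100 °C) should give ethyl (3R)-3-(3,4-dimethoxyphenyl)-4,4-diethoxybutanoate F5. Mild aqueous acid (1 M HCl, THF, 0 °C) should give ethyl (3R)-3-(3,4-dimethoxyphenyl)-4-oxobutanoate F6, used at once because this α-aryl aldehyde can epimerise. Wittig reaction with 2 in CH2Cl2 should give ethyl (3S,4E)-3-(3,4-dimethoxyphenyl)-6-oxohept-4-enoate F7. Addition of 4 to this enone under the conditions of step 2 should then give 7.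

3. Step 5. Under excess amide base the ester enolate may undergo Claisen-type self-condensation or ketene formation, the amide may attack sulfur and return the ketone, or an allene may form. The fallback sets out from 7 and returns at 9; it carries the chain end as a carboxylate, which is neither electrophilic nor readily enolised. Saponification of 7 (LiOH, THF/H2O) should give (3S,4S)-3-(3,4-dimethoxyphenyl)-4-(3,5-dimethoxyphenyl)-6-oxoheptanoic acid F8. KN(SiMe3)2 (2.1 equiv) followed by the triflimide of step 4 should give (3S,4S)-3-(3,4-dimethoxyphenyl)-4-(3,5-dimethoxyphenyl)-6-[(trifluoromethanesulfonyl)oxy]hept-6-enoic acid F9. LiN(iPr)2 (excess, THF, −78 °C) should give (3S,4S)-3-(3,4-dimethoxyphenyl)-4-(3,5-dimethoxyphenyl)hept-6-ynoic acid F10. Esterification (EtI, K2CO3, DMF) should give 9.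

**Further compounds**
F1 | step 7 | (3S,4S,7E)-3-(3,4-dimethoxyphenyl)-4-(3,5-dimethoxyphenyl)-6-oxo-8-phenyloct-7-enoic acid | O=C(/C=C/c1ccccc1)C[C@H](c1cc(OC)cc(OC)c1)[C@@H](c1ccc(OC)c(OC)c1)CC(=O)O
F2 | step 7 | (3S,4S,7E)-3-(3,4-dimethoxyphenyl)-4-(3,5-dimethoxyphenyl)-6-{[(4-methylphenyl)sulfonyl]methylidene}-8-phenyloct-7-enoic acid | Cc1ccc(cc1)S(=O)(=O)C=C(/C=C/c1ccccc1)C[C@H](c1cc(OC)cc(OC)c1)[C@@H](c1ccc(OC)c(OC)c1)CC(=O)O
F3 | step 7 | Se-phenyl (3S,4S,7E)-3-(3,4-dimethoxyphenyl)-4-(3,5-dimethoxyphenyl)-6-{[(4-methylphenyl)sulfonyl]methylidene}-8-phenyloct-7-eneselenoate | Cc1ccc(cc1)S(=O)(=O)C=C(/C=C/c1ccccc1)C[C@H](c1cc(OC)cc(OC)c1)[C@@H](c1ccc(OC)c(OC)c1)CC(=O)[Se]c1ccccc1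
F4 | step 3 | ethyl (E)-4,4-diethoxybut-2-enoate | CCOC(=O)/C=C/C(OCC)OCC
F5 | step 3 | ethyl (3R)-3-(3,4-dimethoxyphenyl)-4,4-diethoxybutanoate | CCOC(OCC)[C@@H](c1ccc(OC)c(OC)c1)CC(=O)OCC
F6 | step 3 | ethyl (3R)-3-(3,4-dimethoxyphenyl)-4-oxobutanoate | O=C[C@@H](c1ccc(OC)c(OC)c1)CC(=O)OCC
F7 | step 3 | ethyl (3S,4E)-3-(3,4-dimethoxyphenyl)-6-oxohept-4-enoate | CC(=O)/C=C/[C@@H](c1ccc(OC)c(OC)c1)CC(=O)OCC
F8 | step 5 | (3S,4S)-3-(3,4-dimethoxyphenyl)-4-(3,5-dimethoxyphenyl)-6-oxoheptanoic acid | CC(=O)C[C@H](c1cc(OC)cc(OC)c1)[C@@H](c1ccc(OC)c(OC)c1)CC(=O)O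
F9 | step 5 | (3S,4S)-3-(3,4-dimethoxyphenyl)-4-(3,5-dimethoxyphenyl)-6-[(trifluoromethanesulfonyl)oxy]hept-6-enoic acid | C=C(OS(=O)(=O)C(F)(F)F)C[C@H](c1cc(OC)cc(OC)c1)[C@@H](c1ccc(OC)c(OC)c1)CC(=O)O
F10 | step 5 | (3S,4S)-3-(3,4-dimethoxyphenyl)-4-(3,5-dimethoxyphenyl)hept-6-ynoic acid | C#CC[C@H](c1cc(OC)cc(OC)c1)[C@@H](c1ccc(OC)c(OC)c1)CC(=O)O
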